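**Retrosynthetic overview**

- The last operation only removes a temporary C4 oxygen (radical deoxygenation). Before that, both rings of the cis-fused cyclopenta[c]isoxazolidine are disconnected together, at O–C3 and C3a–C6a, back to a monocyclic 2,3-dialkyloxaziridine.
- Key event: the three-membered O–N–C ring (its carbon is the future C6a) opens at C–O to a nitrone and takes up the tethered Z-configured C3a=C3 alkene. The oxaziridine thus grows by two carbons into the isoxazolidine while the same C3a–C6a bond closes the cyclopentane.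
- Enabling feature: a strained O–N–C6a ring whose nitrogen lone pair assists C6a–O heterolysis, a three-carbon tether (C6–C5–C4) from that carbon to a Z-alkene, and a temporary allylic C4–OSi stereocentre that fixes the π-face by allylic 1,3-strain.
- The oxaziridine comes from peracid oxidation of the aldimine of a (4R,5Z)-4-silyloxy-tetradec-5-enal and 13-(pyridin-3-yl)tridecan-1-amine. The aldehyde comes from (R)-5-(hydroxymethyl)oxolan-2-one by Z-selective Wittig olefination, and both pyridylalkyl chains come from one batch of laterally lithiated 3-methylpyridine.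
- Ring order: pyridines carried from the start; oxaziridine; then isoxazolidine and cyclopentane simultaneously in the key step.

Key step: step 12

Remark: the target is read as (3S,3aS,6aR), with H-3, H-3a and H-6a all cis and the octyl chain on the concave face; the sense of induction by the temporary C4 centre rests on an allylic 1,3-strain model.

**Step 1**
Reactants: 1 3-methylpyridine
Product: 2 (pyridin-3-ylmethyl)lithium (THF solution)
Conditions: LiN(i-Pr)2 (1.05 equiv), THF, −78 °C; the cold solution is not stored but divided at once by cannula between steps 2 and 3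
Reagents that add atoms: lithium diisopropylamide, [Li]N(C(C)C)C(C)C
Why: Lateral lithiation of the methyl group of 3-methylpyridine by the hindered amide base should give the picolyl anion, and one batch serves both chain alkylations, which are run side by side.

**Step 2**
Reactants: 2 (pyridin-3-ylmethyl)lithium; 3 1,8-dibromooctane
Product: 4 3-(9-bromononyl)pyridine
Conditions: solution of 2 added by cannula to 3 (3 equiv), THF, −78 °C to rt
Reagents that add atoms: none
Why: SN2 alkylation of the picolyl anion by inverse addition to an excess of the dibromide should give the mono-alkylated bromide, the excess suppressing double substitution.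

**Step 3**
Reactants: 2 (pyridin-3-ylmethyl)lithium; 5 1,12-dibromododecane
Product: 6 3-(13-bromotridecyl)pyridine
Conditions: solution of 2 added by cannula to 5 (3 equiv), THF, −78 °C to rt
Reagents that add atoms: none
Why: The same SN2 alkylation of the picolyl anion with the twelve-carbon dibromide should deliver the thirteen-carbon bromide.

**Step 4**
Reactants: 6 3-(13-bromotridecyl)pyridine
Product: 9 13-(pyridin-3-yl)tridecan-1-amine, via alkyl azide 7 (not isolated), via iminophosphorane 8 (not isolated)
Conditions: NaN3, DMF, 60 °C; then PPh3, THF–H2O, 50 °C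
Reagents that add atoms: sodium azide, [Na+].[N-]=[N+]=[N-]
Why: SN2 azide displacement followed by Staudinger reduction should give the primary amine without over-alkylation.

**Step 5**
Reactants: 4 3-(9-bromononyl)pyridine
Product: 10 triphenyl[9-(pyridin-3-yl)nonyl]phosphonium bromide
Conditions: PPh3 (2 equiv), MeCN, reflux
Reagents that add atoms: triphenylphosphine, c1ccc(cc1)P(c1ccccc1)c1ccccc1
Why: SN2 quaternisation of the soft phosphine at the primary bromide (phosphonium salt formation) should outrun self-alkylation of the pyridine nitrogen when the phosphine is in excess.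

**Step 6**
Reactants: 11 (5R)-5-(hydroxymethyl)oxolan-2-one
Product: 12 (2R)-5-oxooxolane-2-carbaldehyde
Conditions: Dess–Martin periodinane, CH2Cl2, 0 °C to rt; used crude
Reagents that add atoms: none
Why: Dess–Martin oxidation of the primary alcohol under neutral, non-enolising conditions should give the configurationally labile α-oxy aldehyde without touching its stereocentre.

**Step 7**
Reactants: 10 triphenyl[9-(pyridin-3-yl)nonyl]phosphonium bromide; 12 (2R)-5-oxooxolane-2-carbaldehyde
Product: 14 (5R)-5-[(1Z)-10-(pyridin-3-yl)dec-1-en-1-yl]oxolan-2-one, via phosphorus ylide 13 (not isolated)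
Conditions: NaN(SiMe3)2, THF, −78 °C; then 12, −78 °C to 0 °C
Reagents that add atoms: none
Why: Lithium-free Wittig olefination with a non-stabilised ylide should give the Z-alkene under kinetic control, the aldehyde reacting far faster than the lactone carbonyl and the low temperature protecting the α-stereocentre.

**Step 8**
Reactants: 14 (5R)-5-[(1Z)-10-(pyridin-3-yl)dec-1-en-1-yl]oxolan-2-one
Product: 15 (4R,5Z)-4-hydroxy-N-methoxy-N-methyl-14-(pyridin-3-yl)tetradec-5-enamide
Conditions: MeNH(OMe)·HCl, i-PrMgCl, THF, −20 °C to 0 °C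
Reagents that add atoms: N,O-dimethylhydroxylamine hydrochloride, CNOC.Cl
Why: Aminolysis of the lactone by the chloromagnesium amide (Weinreb amide formation) should open the ring without affecting the carbinol centre or the Z-alkene.

**Step 9**
Reactants: 15 (4R,5Z)-4-hydroxy-N-methoxy-N-methyl-14-(pyridin-3-yl)tetradec-5-enamide
Product: 16 (4R,5Z)-4-[(tert-butyldimethylsilyl)oxy]-N-methoxy-N-methyl-14-(pyridin-3-yl)tetradec-5-enamide
Conditions: t-BuMe2SiCl, imidazole, DMF, rt
Reagents that add atoms: tert-butyldimethylsilyl chloride, CC(C)(C)[Si](C)(C)Cl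
Why: Silyl ether formation at the secondary allylic alcohol blocks relactonisation and installs the bulky group that later directs the cycloaddition.

**Step 10**
Reactants: 16 (4R,5Z)-4-[(tert-butyldimethylsilyl)oxy]-N-methoxy-N-methyl-14-(pyridin-3-yl)tetradec-5-enamide
Product: 17 (4R,5Z)-4-[(tert-butyldimethylsilyl)oxy]-14-(pyridin-3-yl)tetradec-5-enal
Conditions: i-Bu2AlH (2.2 equiv), THF, −78 °C; aq. KNaC4H4O6
Reagents that add atoms: none
Why: Weinreb amide reduction should stop at the chelated tetrahedral intermediate, which releases the aldehyde only on work-up.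

**Step 11**
Reactants: 17 (4R,5Z)-4-[(tert-butyldimethylsilyl)oxy]-14-(pyridin-3-yl)tetradec-5-enal; 9 13-(pyridin-3-yl)tridecan-1-amine
Product: 19 trans-3-[(3R,4Z)-3-[(tert-butyldimethylsilyl)oxy]-13-(pyridin-3-yl)tridec-4-en-1-yl]-2-[13-(pyridin-3-yl)tridecyl]oxaziridine (both ring diastereomers), via aldimine 18 (not isolated)
Conditions: MgSO4, CH2Cl2, rt; filter; then mCPBA (1.05 equiv), CH2Cl2, −40 °C to 0 °C
Reagents that add atoms: meta-chloroperoxybenzoic acid, OOC(=O)c1cccc(Cl)c1
Why: Condensation gives the E-aldimine, and peracid oxidation of its C=N bond (imine-to-oxaziridine oxidation) should be much faster at low temperature than epoxidation of the Z-alkene or N-oxidation of the pyridines; the two new ring centres form without control and are erased in step 12.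

**Step 12**
Reactants: 19 trans-oxaziridine
Product: 21 (3S,3aS,4R,6aR)-4-[(tert-butyldimethylsilyl)oxy]-3-[8-(pyridin-3-yl)octyl]-1-[13-(pyridin-3-yl)tridecyl]hexahydro-1H-cyclopenta[c]isoxazole, via nitrone 20 (not isolated)
Conditions: pyridinium p-toluenesulfonate (0.2 equiv), (CF3)2CHOH–PhMe 1:4, 40 °C; then 95 °C, sealed tube
Reagents that add atoms: none
Why: Proposed new method: activation of the ring oxygen by the weak acid and the hydrogen-bond-donating solvent should break the strained C–O bond of the oxaziridine with help from the nitrogen lone pair (opening to the N-hydroxyiminium ion, then loss of its O–H proton) and give the Z-aldonitrone 20, whose C=N–O unit adds in a concerted, suprafacial intramolecular 1,3-dipolar cycloaddition across the tethered Z-alkene, so that the two alkene carbons are in effect inserted into the former C–O bond. The closest known reaction types are the acid-catalysed or thermal isomerisation of 3-aryloxaziridines to nitrones and the thermal [3+2] ring expansion of 2-alkyl-3-aryloxaziridines with alkenes to isoxazolidines; a 3-alkyl oxaziridine reacting intramolecularly has not been shown. The isoxazolidine closes by the two new bonds O–C3 and C3a–C6a (growth of the three-membered O–N–C ring by two carbons), and the cyclopentane closes at the same moment through the C3a–C6a bond in the fused, 5-exo sense dictated by the three-carbon tether. C3 and C3a are set relative to each other by the Z-alkene geometry, which places the octyl chain cis to C4 and H-3 cis to H-3a; C6a is set by the cis ring fusion that the short tether enforces; the absolute sense is set by the (R)-C4 silyloxy centre, because allylic 1,3-strain keeps H-4 in the plane of the Z-alkene and the tether can then deliver the nitrone carbon only to the face anti to the silyloxy group. The step needs C–O and not N–O cleavage of the oxaziridine, which the nitrogen-stabilised cation and the absence of metals, light and radical initiators should secure, and it needs face selectivity and fused regiochemistry, which the C4 centre next to a Z-alkene and the tether length should secure.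

**Step 13**
Reactants: 21 silyl ether of the bicycle
Product: 22 (3S,3aR,4R,6aR)-3-[8-(pyridin-3-yl)octyl]-1-[13-(pyridin-3-yl)tridecyl]hexahydro-1H-cyclopenta[c]isoxazol-4-ol
Conditions: Bu4NF, THF, rt to 40 °C
Reagents that add atoms: none
Why: Fluoride-mediated silyl ether cleavage should free the C4 alcohol under conditions inert to the N–O bond and the pyridines.

**Step 14**
Reactants: 22 bicyclic C4 alcohol
Product: 23 O-[(3S,3aR,4R,6aR)-3-[8-(pyridin-3-yl)octyl]-1-[13-(pyridin-3-yl)tridecyl]hexahydro-1H-cyclopenta[c]isoxazol-4-yl] 1H-imidazole-1-carbothioate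
Conditions: 1,1'-thiocarbonyldiimidazole, 4-(dimethylamino)pyridine (cat.), ClCH2CH2Cl, 70 °C
Reagents that add atoms: 1,1'-thiocarbonyldiimidazole, S=C(n1ccnc1)n1ccnc1
Why: Thioacylation of the secondary alcohol gives the imidazolyl thionocarbonate needed for radical deoxygenation, the weakly nucleophilic ring and pyridine nitrogens reacting only reversibly.

**Step 15**
Reactants: 23 imidazolyl thionocarbonate
Product: 24 pyrinodemin B, (3S,3aS,6aR)-3-[8-(pyridin-3-yl)octyl]-1-[13-(pyridin-3-yl)tridecyl]hexahydro-1H-cyclopenta[c]isoxazole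
Conditions: Bu3SnH, azobisisobutyronitrile (cat.), PhMe, 100 °C
Reagents that add atoms: none
Why: Barton–McCombie deoxygenation: the stannyl radical adds to C=S, the C4–O bond fragments to a secondary cyclopentyl radical that is reduced by the tin hydride, no stereocentre being created and the three set in step 12 remaining untouched.

**Compound list**

1 | 3-methylpyridine | Cc1cccnc1 | starting material
2 | (pyridin-3-ylmethyl)lithium | [Li]Cc1cccnc1 | intermediate
3 | 1,8-dibromooctane | BrCCCCCCCCBr | starting material
4 | 3-(9-bromononyl)pyridine | BrCCCCCCCCCc1cccnc1 | intermediate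
5 | 1,12-dibromododecane | BrCCCCCCCCCCCCBr | starting material
6 | 3-(13-bromotridecyl)pyridine | BrCCCCCCCCCCCCCc1cccnc1 | intermediate
7 | 3-(13-azidotridecyl)pyridine | [N-]=[N+]=NCCCCCCCCCCCCCc1cccnc1 | intermediate
8 | triphenyl{[13-(pyridin-3-yl)tridecyl]imino}phosphorane | c1ccc(cc1)P(c1ccccc1)(c1ccccc1)=NCCCCCCCCCCCCCc1cccnc1 | intermediate
9 | 13-(pyridin-3-yl)tridecan-1-amine | NCCCCCCCCCCCCCc1cccnc1 | intermediate
10 | triphenyl[9-(pyridin-3-yl)nonyl]phosphonium bromide | [Br-].c1ccc(cc1)[P+](c1ccccc1)(c1ccccc1)CCCCCCCCCc1cccnc1 | intermediate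
11 | (5R)-5-(hydroxymethyl)oxolan-2-one | O=C1CC[C@H](CO)O1 | starting material
12 | (2R)-5-oxooxolane-2-carbaldehyde | O=C1CC[C@H](C=O)O1 | intermediate
13 | triphenyl[9-(pyridin-3-yl)nonylidene]phosphorane | c1ccc(cc1)P(c1ccccc1)(c1ccccc1)=CCCCCCCCCc1cccnc1 | intermediate
14 | (5R)-5-[(1Z)-10-(pyridin-3-yl)dec-1-en-1-yl]oxolan-2-one | O=C1CC[C@H](/C=C\CCCCCCCCc2cccnc2)O1 | intermediate
15 | (4R,5Z)-4-hydroxy-N-methoxy-N-methyl-14-(pyridin-3-yl)tetradec-5-enamide | CON(C)C(=O)CC[C@@H](O)/C=C\CCCCCCCCc1cccnc1 | intermediate
16 | (4R,5Z)-4-[(tert-butyldimethylsilyl)oxy]-N-methoxy-N-methyl-14-(pyridin-3-yl)tetradec-5-enamide | CON(C)C(=O)CC[C@@H](O[Si](C)(C)C(C)(C)C)/C=C\CCCCCCCCc1cccnc1 | intermediate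
17 | (4R,5Z)-4-[(tert-butyldimethylsilyl)oxy]-14-(pyridin-3-yl)tetradec-5-enal | O=CCC[C@@H](O[Si](C)(C)C(C)(C)C)/C=C\CCCCCCCCc1cccnc1 | intermediate
18 | (1E,4R,5Z)-4-[(tert-butyldimethylsilyl)oxy]-14-(pyridin-3-yl)-N-[13-(pyridin-3-yl)tridecyl]tetradec-5-en-1-imine | c1cncc(CCCCCCCCCCCCC/N=C/CC[C@@H](O[Si](C)(C)C(C)(C)C)/C=C\CCCCCCCCc2cccnc2)c1 | intermediate
19 | trans-3-[(3R,4Z)-3-[(tert-butyldimethylsilyl)oxy]-13-(pyridin-3-yl)tridec-4-en-1-yl]-2-[13-(pyridin-3-yl)tridecyl]oxaziridine, both ring diastereomers (configuration at the ring carbon and the ring nitrogen left undefined) | c1cncc(CCCCCCCCCCCCCN2OC2CC[C@@H](O[Si](C)(C)C(C)(C)C)/C=C\CCCCCCCCc2cccnc2)c1 | intermediate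
20 | (1Z,4R,5Z)-4-[(tert-butyldimethylsilyl)oxy]-14-(pyridin-3-yl)-N-[13-(pyridin-3-yl)tridecyl]tetradec-5-en-1-imine N-oxide (nitrone) | c1cncc(CCCCCCCCCCCCC/[N+]([O-])=C/CC[C@@H](O[Si](C)(C)C(C)(C)C)/C=C\CCCCCCCCc2cccnc2)c1 | intermediate
21 | (3S,3aS,4R,6aR)-4-[(tert-butyldimethylsilyl)oxy]-3-[8-(pyridin-3-yl)octyl]-1-[13-(pyridin-3-yl)tridecyl]hexahydro-1H-cyclopenta[c]isoxazole; H-3, H-3a, H-6a all cis, silyloxy group cis to H-3a | c1cncc(CCCCCCCCCCCCCN2O[C@@H](CCCCCCCCc3cccnc3)[C@H]3[C@H](O[Si](C)(C)C(C)(C)C)CC[C@H]32)c1 | intermediate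
22 | (3S,3aR,4R,6aR)-3-[8-(pyridin-3-yl)octyl]-1-[13-(pyridin-3-yl)tridecyl]hexahydro-1H-cyclopenta[c]isoxazol-4-ol | c1cncc(CCCCCCCCCCCCCN2O[C@@H](CCCCCCCCc3cccnc3)[C@H]3[C@H](O)CC[C@H]32)c1 | intermediate
23 | O-[(3S,3aR,4R,6aR)-3-[8-(pyridin-3-yl)octyl]-1-[13-(pyridin-3-yl)tridecyl]hexahydro-1H-cyclopenta[c]isoxazol-4-yl] 1H-imidazole-1-carbothioate | c1cncc(CCCCCCCCCCCCCN2O[C@@H](CCCCCCCCc3cccnc3)[C@H]3[C@H](OC(=S)n4ccnc4)CC[C@H]32)c1 | intermediate
24 | pyrinodemin B, (3S,3aS,6aR)-3-[8-(pyridin-3-yl)octyl]-1-[13-(pyridin-3-yl)tridecyl]hexahydro-1H-cyclopenta[c]isoxazole | c1cncc(CCCCCCCCCCCCCN2O[C@@H](CCCCCCCCc3cccnc3)[C@H]3CCC[C@H]32)c1 | target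

**Step count and risks**

Total step count: 15. Longest linear sequence: 12 steps (steps 1, 2, 5, 7, 8, 9, 10, 11, 12, 13, 14, 15, from 3-methylpyridine).

Steps most likely to fail:

1. Step 12 (Proposed new method). What may go wrong: cleavage of the N–O instead of the C–O bond of the oxaziridine (rearrangement to an amide or fragmentation back to carbonyl compounds), or ring opening that is not followed by cycloaddition. Fallback with known chemistry, setting out from 6 and 17 and returning at 21: 6 is used to N-alkylate tert-butyl N-(tert-butoxycarbonyloxy)carbamate (K2CO3, DMF) to give tert-butyl N-[(tert-butoxycarbonyl)oxy]-N-[13-(pyridin-3-yl)tridecyl]carbamate F1. Both carbamate groups are removed with CF3CO2H in CH2Cl2 followed by basic work-up to give N-[13-(pyridin-3-yl)tridecyl]hydroxylamine F2. Condensation of F2 with aldehyde 17 (MgSO4, CH2Cl2) gives nitrone 20 directly, and heating in PhMe at 100 °C (thermal intramolecular nitrone–alkene cycloaddition) should give 21 under the same stereocontrol.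

2. Step 7. What may go wrong: base-induced epimerisation at the α-oxy stereocentre of the aldehyde during ylide addition, and incomplete Z-selectivity. Fallback setting out from 2 and returning at 14: a further portion of the solution of picolyllithium 2 is alkylated with 1,7-dibromoheptane to 3-(8-bromooctyl)pyridine F3, which is displaced with LiC≡CH·H2NCH2CH2NH2 in DMSO to 3-(dec-9-yn-1-yl)pyridine F4. Acyl Sonogashira coupling of F4 with methyl 4-chloro-4-oxobutanoate (PdCl2(PPh3)2, CuI, Et3N) gives methyl 4-oxo-14-(pyridin-3-yl)tetradec-5-ynoate F5. Noyori transfer hydrogenation with RuCl[(R,R)-TsDPEN](p-cymene) in HCO2H–Et3N, the catalyst enantiomer expected to give the R carbinol, should give methyl (4R)-4-hydroxy-14-(pyridin-3-yl)tetradec-5-ynoate F6. Lactonisation (p-toluenesulfonic acid, PhMe) gives (5R)-5-[10-(pyridin-3-yl)dec-1-yn-1-yl]oxolan-2-one F7, and semihydrogenation (H2, Pd/CaCO3 poisoned with Pb(OAc)2, quinoline) gives 14, so that neither an enolisable aldehyde nor a kinetic olefination is needed.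

3. Step 15. What may go wrong: attack of stannyl radicals on the N–O bond, or collapse of the thionocarbonate back to the alcohol instead of C–O fragmentation. Fallback setting out from 22 and returning at 24, ionic instead of radical: Dess–Martin oxidation of 22 gives (3S,3aS,6aR)-3-[8-(pyridin-3-yl)octyl]-1-[13-(pyridin-3-yl)tridecyl]hexahydro-1H-cyclopenta[c]isoxazol-4-one F8. Condensation with p-toluenesulfonylhydrazide in MeOH gives the corresponding C4 p-toluenesulfonylhydrazone F9. Reduction with catecholborane in CHCl3 at 0 °C, then NaOAc·3H2O at reflux (hydrazone reduction with loss of sulfinate and dinitrogen), should give the C4 methylene compound 24.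

**Further compounds**

F1 | step 12 | tert-butyl N-[(tert-butoxycarbonyl)oxy]-N-[13-(pyridin-3-yl)tridecyl]carbamate | CC(C)(C)OC(=O)ON(CCCCCCCCCCCCCc1cccnc1)C(=O)OC(C)(C)C
F2 | step 12 | N-[13-(pyridin-3-yl)tridecyl]hydroxylamine | ONCCCCCCCCCCCCCc1cccnc1
F3 | step 7 | 3-(8-bromooctyl)pyridine | BrCCCCCCCCc1cccnc1
F4 | step 7 | 3-(dec-9-yn-1-yl)pyridine | C#CCCCCCCCCc1cccnc1
F5 | step 7 | methyl 4-oxo-14-(pyridin-3-yl)tetradec-5-ynoate | COC(=O)CCC(=O)C#CCCCCCCCCc1cccnc1
F6 | step 7 | methyl (4R)-4-hydroxy-14-(pyridin-3-yl)tetradec-5-ynoate | COC(=O)CC[C@@H](O)C#CCCCCCCCCc1cccnc1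
F7 | step 7 | (5R)-5-[10-(pyridin-3-yl)dec-1-yn-1-yl]oxolan-2-one | O=C1CC[C@H](C#CCCCCCCCCc2cccnc2)O1
F8 | step 15 | (3S,3aS,6aR)-3-[8-(pyridin-3-yl)octyl]-1-[13-(pyridin-3-yl)tridecyl]hexahydro-1H-cyclopenta[c]isoxazol-4-one | c1cncc(CCCCCCCCCCCCCN2O[C@@H](CCCCCCCCc3cccnc3)[C@H]3C(=O)CC[C@H]32)c1
F9 | step 15 | p-toluenesulfonylhydrazone of the C4 ketone F8 (C=N geometry undefined) | c1cncc(CCCCCCCCCCCCCN2O[C@@H](CCCCCCCCc3cccnc3)[C@H]3C(=NNS(=O)(=O)c4ccc(C)cc4)CC[C@H]32)c1
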